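# Proposed total synthesis of CNP0275635.0 by twofold benzannulation of a skipped bis(siloxyalkyne)

## The problem

Target 20 is an achiral dimer in which two identical 8-isobutyryl-5,7-dihydroxy-2,2-dimethylchroman units are joined through their C6 carbons to one sp3 methine that also carries a 5-methylhexyl chain. Each half is a fully substituted benzene ring (C4a, C5, C6, C7, C8, C8a) fused along C4a–C8a to a gem-dimethyl dihydropyran, with the ring oxygen on C8a, the ring methylene on C4a, free hydroxyls on C5 and C7, the bridge on C6 and the ketone on C8. There is no stereocentre, because the bridge carbon carries two constitutionally identical aryl groups; nothing needs stereocontrol and every chiral intermediate may be racemic. The tasks are regiochemical: three phloroglucinol-type oxygens must be told apart, the acyl group must end next to the pyran oxygen and not between the two hydroxyls, and a congested diarylmethine flanked by four ortho oxygens must be made. That diarylmethine is the fragile element: while the rings are electron-rich it can be cleaved or scrambled by strong acid or base through ortho-quinone methides, and the free polyphenol is easily oxidised as its anion. The feature that opens a non-classical route is the order of atoms around each ring, in which C6 lies between the oxygenated C5 and C7 and the fused pair C4a–C8a carries the pyran CH2 and the pyran oxygen. This is the pattern obtained when an ynol ether (C5 and C6) combines with a four-carbon vinylketene (C7, C8, C8a, C4a) released from a cyclobutenone whose enol-ether double bond is already part of the pyran ring. The bridge methine can then exist from the start as an ordinary sp3 carbon between two alkynes.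

## Retrosynthesis

Target 20 is first taken back to its bis(silyl ether) 19 (two O–Si bonds at the C5 oxygens), and then the two C8–acyl bonds are cut, giving bis-chromanol 18. The acyl groups are cut here and not carried through arene formation, because an acyl group on the sp3 carbon of the cyclobutenone would divert the derived vinylketene into a 2-pyranone. In 18, C8 is the only unsubstituted arene carbon and lies ortho to the free C7 hydroxyl, so the forward acylation has one possible site. It must be mild enough to spare the electron-rich diarylmethine.

Bis-chromanol 18 is cut in each arene at C6–C7 and C5–C4a, with C7–C8 opened and re-formed on the way. This leads to bis(siloxyalkyne) 11 and two molecules of the pyran-fused alkoxycyclobutenone 15, which reacts through vinylketene 16. The neighbouring cut, at the two C6–CH bonds, would make the most hindered bond of the molecule last and would need an already differentiated acylchromanol. The other benzannulation mapping, with the ynol-ether carbon as C7, would need a cyclobutenone with an sp3 ring-fusion carbon, which is much less accessible from a 1,3-dione. The chosen cut removes both benzene rings and four skeletal C–C bonds at once and leaves an acyclic diyne and a nine-carbon bicycle. The forward reaction must run twice on one molecule (through mono-annulated 17), follow the polarity of the ynol ether, and proceed without base so that the doubly propargylic C–H of 11 is not isomerised.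

Bis(siloxyalkyne) 11 is cut at its two C(sp)–O bonds, through dilithium bis(ynolate) 10 and dilithium diacetylide 9, back to the terminal skipped diyne 8. Oxygenation of acetylides is preferred to ester-homologation routes to ynolates, which would need a malonate-type diester whose central hydrogen is too acidic. Diyne 8 comes from its C-silylated form 7 by removal of two C–Si bonds. The forward sequence must keep the central C–H intact under strongly basic conditions and place a silyl group on oxygen that is bulky enough to survive heating.

Diyne 7 is cut at one C3–C(sp) bond into propargylic mesylate 5 and alkynylalane 6, which is made in one operation from alkyne 2 and Me3Al. Mesylate 5 goes back through alcohol 4 to aldehyde 1 and lithium acetylide 3 of the same alkyne 2. A double acetylide addition to an ester would be shorter but leaves a tertiary carbinol to deoxygenate, and alkylation of a pentadiynyl anion would give allenes. The chosen cut uses one cheap alkyne twice and leads to a symmetric product. The forward substitution must take place at the propargylic carbon and not at the distal alkyne carbon.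

Cyclobutenone 15 is cut at the O–C(CH3)2 bond to the 2-prenyl enol 14, and 14 at its C2–CH2 bond to cyclobutane-1,3-dione 12 and prenyl acetate 13. Assembling the four-membered ring by ketene cycloaddition onto a tethered ynol ether would be longer. The dione route gives the bicycle in two steps, and because 12 is symmetric the ring closure can give only one product. The forward steps require C-allylation of a very acidic dione and a ring closure cool enough to keep the cyclobutenone closed.

## Roads not taken

Alternative 1: The cut is made inside each benzene ring at C7–C8. Both acylphloroglucinol rings are folded from a tetraketide-like chain stored as the bis-pyrone 3,3'-(6-methylheptane-1,1-diyl)bis[4-(benzyloxy)-6-(3-methyl-2-oxobutyl)-2H-pyran-2-one] A1.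
- Forward key step: Mg(OMe)2 in methanol would open both lactones, and the doubly activated side-chain methylene of each half would close onto the freed ester by Claisen condensation. The product is 1,1'-{(6-methylheptane-1,1-diyl)bis[4-(benzyloxy)-2,6-dihydroxy-3,1-phenylene]}bis(2-methylpropan-1-one) A2.
- Merits: the chemistry is of a known polyketide type. The acyl group is present from the start, so no late acylation of a diarylmethine is needed. The bridge is made at the pyrone stage, where C3 of a 4-hydroxypyrone condenses readily with an aldehyde. The C5 oxygen emerges already differentiated as a benzyl ether.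
- Weak points: A2 does not yet contain the pyran rings. Two C-prenylations at the last arene C–H, two cyclisations and a debenzylation (or the annulation of Alternative 3) still follow. A1 needs side-chain acylation, dimerisation and O-benzylation of a hindered 4-hydroxypyrone, which can also alkylate at the lactone oxygen. In the key step the Claisen closure must win over aldol closure on both halves.
- Comparison: this road is better in precedent, since no step is unprecedented, and in placing the ketone early. The chosen plan sets against it that its key step delivers the complete chroman skeleton with every substituent position fixed, and that the sequence after the key step is two steps instead of four or five.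

Alternative 2: The cut is made at O1–C2 of both pyran rings.
- Forward key step: catalytic acid (TsOH or Bi(OTf)3) would protonate both prenyl alkenes of 1,1'-{(6-methylheptane-1,1-diyl)bis[4-(benzyloxy)-2,6-dihydroxy-5-(3-methylbut-2-en-1-yl)-3,1-phenylene]}bis(2-methylpropan-1-one) A3. Each tertiary cation would be trapped by the adjacent free hydroxyl, giving 1,1'-[(6-methylheptane-1,1-diyl)bis(5-benzyloxy-7-hydroxy-2,2-dimethylchroman-6,8-diyl)]bis(2-methylpropan-1-one) A4. Hydrogenolysis of A4 then gives 20.
- Merits: the route is short and biomimetic, and each reaction type is known. The benzyl group on the C5 oxygen leaves only the C8a hydroxyl to close the ring, so the direction of cyclisation is secured. The acyl groups deactivate the rings and stabilise the diarylmethine during the acid step.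
- Weak points: A3 must be made by dimerising, with aldehyde 1, a monomer that is already C-prenylated, at its last free and hindered arene carbon. C-prenylation of acylphloroglucinols typically gives C/O and mono/bis mixtures. The trapping hydroxyl is the ketone-chelated, least nucleophilic one. Acid strong enough to protonate the alkene can also cleave benzyl ethers or reverse the diarylmethane formation.
- Comparison: this road is shorter than the chosen plan and rests entirely on known reactions. That is a real advantage. The chosen plan sets against it regiochemistry fixed by mechanism and not by protecting-group choice and separations, a bridge carbon that is never formed by a hindered arene–aldehyde condensation, and no benzyl ethers to remove. It pays for this with one untested step.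

Alternative 3: The cut is made at C4a–C4 and O1–C2 of each pyran.
- Forward key step: condensation of A2 with two equivalents of 3-methylbut-2-enal A5, mediated by ethylenediammonium diacetate (Knoevenagel-type addition at C4a, dehydration, oxa-6π electrocyclisation), would give the bis-chromene 1,1'-[(6-methylheptane-1,1-diyl)bis(5-benzyloxy-7-hydroxy-2,2-dimethyl-2H-chromene-6,8-diyl)]bis(2-methylpropan-1-one) A6. One hydrogenation over Pd/C would then saturate both chromene double bonds and remove both benzyl groups, giving 20.
- Merits: this is the most step-economic route. There is no C-prenylation problem, the benzyl ether again directs ring closure to the C8a oxygen, and the last step performs two tasks.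
- Weak points: the arene carbon that must attack the enal is deactivated by the acyl group and flanked by a benzyloxy and a chelated hydroxyl. The reaction has to succeed twice on a hindered dimer under amine and heat, conditions under which ortho-hydroxy diarylmethanes can fragment and recombine through ortho-quinone methides. Unless A2 is made by the long pyrone route of Alternative 1, it comes from a monomer with two equivalent nucleophilic carbons, so condensation with aldehyde 1 can run on to oligomers.
- Comparison: this road is clearly shorter and better precedented. The chosen plan sets against it control of every substituent position and an assembly of the diarylmethine that cannot oligomerise, because the bridge carbon is made from monofunctional partners before any arene exists.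

Key step: step 8

Assumption: aldehyde 1 and dione 12 are taken as purchasable, and all chiral intermediates (4, 5, 17) are handled as racemates because their stereogenic carbon becomes the non-stereogenic bridge.

## Route

Step 1
Reactants: 1 6-methylheptanal; 2 ethynyltrimethylsilane
Product: 4 8-methyl-1-(trimethylsilyl)non-1-yn-3-ol (racemic), via lithium (trimethylsilyl)acetylide 3 (not isolated)
Conditions: 2, n-BuLi, THF, −78 °C; then 1, −78 → 0 °C
Reagents that add atoms: none
Why: 1,2-Addition of a lithium acetylide to an unhindered aliphatic aldehyde; the carbinol centre forms as the racemate, which is of no consequence because this carbon becomes the non-stereogenic bridge in 7.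

Step 2
Reactants: 4 8-methyl-1-(trimethylsilyl)non-1-yn-3-ol
Product: 5 8-methyl-1-(trimethylsilyl)non-1-yn-3-yl methanesulfonate (racemic)
Conditions: MsCl, Et3N, CH2Cl2, −20 → 0 °C
Reagents that add atoms: methanesulfonyl chloride, CS(=O)(=O)Cl
Why: Sulfonylation of a secondary alcohol with a sulfonyl chloride and amine base; the silyl-capped alkyne is inert, and the mesylate is carried on cold and unpurified because secondary propargylic sulfonates ionise readily.

Step 3
Reactants: 5 8-methyl-1-(trimethylsilyl)non-1-yn-3-yl methanesulfonate; 2 ethynyltrimethylsilane
Product: 7 3-(5-methylhexyl)-1,5-bis(trimethylsilyl)penta-1,4-diyne, via dimethyl[(trimethylsilyl)ethynyl]aluminium 6 (not isolated)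
Conditions: 2, Me3Al, Et3N (10 mol %), toluene, rt → 50 °C; then 5, 0 °C → rt
Reagents that add atoms: none
Why: Amine-catalysed alumination of the terminal alkyne by Me3Al (loss of methane) gives alkynylalane 6 directly, without an alkali-metal acetylide, and this then displaces the propargylic sulfonate. Aluminium binds the mesylate oxygen, assists ionisation and delivers the alkynyl group (which transfers in preference to methyl) to the propargylic carbon in a non-coordinating solvent, while the trimethylsilyl group on the electrophile shields the distal alkyne carbon against SN2' attack; the former stereocentre ends with two identical alkynyl groups.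

Step 4
Reactants: 7 3-(5-methylhexyl)-1,5-bis(trimethylsilyl)penta-1,4-diyne
Product: 8 3-(5-methylhexyl)penta-1,4-diyne
Conditions: K2CO3 (cat.), MeOH, 0 °C → rt
Reagents that add atoms: none
Why: Protodesilylation of alkynyl C–Si bonds by catalytic methoxide; run cold and brief so that the doubly propargylic C–H is not isomerised.

Step 5
Reactants: 8 3-(5-methylhexyl)penta-1,4-diyne
Product: 11 3-(5-methylhexyl)-1,5-bis(triisopropylsilyloxy)penta-1,4-diyne, via dilithium diacetylide 9 (not isolated), via dilithium bis(ynolate) 10 (not isolated)
Conditions: n-BuLi, THF, −78 °C; LiOOt-Bu (t-BuOOH + LiN(SiMe3)2), −78 → 0 °C; i-Pr3SiOTf, −78 → 0 °C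
Reagents that add atoms: tert-butyl hydroperoxide, CC(C)(C)OO; triisopropylsilyl trifluoromethanesulfonate, CC(C)[Si](C(C)C)(C(C)C)OS(=O)(=O)C(F)(F)F
Why: Electrophilic oxygenation of lithium acetylides with lithium tert-butyl peroxide (attack at peroxide oxygen, loss of tert-butoxide) gives ynolates that the bulky silyl triflate traps on oxygen; the two anionic termini disfavour removal of the central proton, and triisopropylsilyl is chosen because smaller silyl ynol ethers rearrange to silylketenes on heating.

Step 6
Reactants: 12 cyclobutane-1,3-dione; 13 3-methylbut-2-en-1-yl acetate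
Product: 14 3-hydroxy-2-(3-methylbut-2-en-1-yl)cyclobut-2-en-1-one
Conditions: Pd(PPh3)4 (cat.), THF, rt → 40 °C; 12 in excess
Reagents that add atoms: none
Why: Tsuji–Trost allylation of a cyclic 1,3-dione: zerovalent palladium ionises the allylic acetate, the liberated acetate deprotonates the strongly acidic dione, and the soft enolate attacks the unsubstituted terminus of the 1,1-dimethylallyl ligand; any O-allyl enol ether re-ionises under the catalyst and funnels to the C-allylated product, and excess dione limits double allylation.

Step 7
Reactants: 14 3-hydroxy-2-(3-methylbut-2-en-1-yl)cyclobut-2-en-1-one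
Product: 15 3,3-dimethyl-2-oxabicyclo[4.2.0]oct-1(6)-en-7-one
Conditions: Amberlyst 15, CH2Cl2, rt
Reagents that add atoms: none
Why: Acid-catalysed Markovnikov hydroalkoxylation of the prenyl alkene by the enol oxygen (6-endo capture of the tertiary cation), the standard closure of 2-prenyl-1,3-diones to 2,2-dimethyldihydropyrans; both oxygens of the symmetric dione give the same product, and room temperature keeps the cyclobutenone closed.

Step 8
Reactants: 11 3-(5-methylhexyl)-1,5-bis(triisopropylsilyloxy)penta-1,4-diyne; 15 3,3-dimethyl-2-oxabicyclo[4.2.0]oct-1(6)-en-7-one
Product: 18 6,6'-(6-methylheptane-1,1-diyl)bis[2,2-dimethyl-5-(triisopropylsilyloxy)chroman-7-ol], via pyran-fused vinylketene 16 (not isolated), via mono-annulated siloxyalkyne phenol 17 (not isolated)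
Conditions: toluene (degassed), 120 °C, sealed tube; 15 (2.5 equiv)
Reagents that add atoms: none
Why: Proposed new method: heating opens cyclobutenone 15 by a conrotatory four-electron process to vinylketene 16, whose ketene C=C adds [2+2] to a siloxyalkyne of 11 with the ketene carbonyl carbon bonding to the alkyne carbon that carries the bridge (the nucleophilic β-carbon of the ynol ether) and the ketene α-carbon bonding to the silyloxy-bearing carbon, which makes C6–C7 and C5–C4a. The spiro 4-alkenylcyclobutenone so formed reopens to a dienylketene, and each benzene ring then closes by a thermal disrotatory six-electron electrocyclisation between the ketene carbon and the exocyclic enol-ether methylene (re-forming C7–C8), followed by enolisation to the C7 phenol; the sequence repeats on the second alkyne through 17. The closest known reaction type is the Danheiser benzannulation of cyclobutenones with siloxyalkynes to resorcinol monosilyl ethers, which has not been run twice on a skipped diyne nor with a pyran-fused 3-alkoxycyclobutenone. No stereocentre is created: the bridge carbon is stereogenic only in 17 and carries two identical aryl groups in 18. The regiochemistry needed (bridge between hydroxyl and silyloxy group, pyran oxygen para to the bridge, C8 left as the only arene CH) follows from the polarisation of the ynol ether and from the fixed positions of the ring oxygen and ring CH2 on the cyclobutenone, and a ring opening of the spiro intermediate in the unproductive sense is reversible and drains through the productive isomer. Chemoselectivity rests on the absence of base, so that the doubly propargylic C–H is not isomerised to an allene, and on the slow release of 16, which keeps ketene dimerisation and O-acylation of the new phenols behind the cycloaddition.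

Step 9
Reactants: 18 6,6'-(6-methylheptane-1,1-diyl)bis[2,2-dimethyl-5-(triisopropylsilyloxy)chroman-7-ol]
Product: 19 1,1'-{(6-methylheptane-1,1-diyl)bis[7-hydroxy-2,2-dimethyl-5-(triisopropylsilyloxy)chroman-6,8-diyl]}bis(2-methylpropan-1-one)
Conditions: i-PrCOCl, TiCl4, CH2Cl2, −78 → −20 °C
Reagents that add atoms: 2-methylpropanoyl chloride, CC(C)C(Cl)=O
Why: Friedel–Crafts acylation of a phenol directed through its aryloxytitanium trichloride (ArOTiCl3): C8 is the only unsubstituted arene carbon, ortho to the C7 oxygen and the ring oxygen and para to the silyloxy group, and the chelated aryl ketone formed is deactivated toward further reaction; low temperature is used to outrun acid cleavage of the diarylmethine.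

Step 10
Reactants: 19 1,1'-{(6-methylheptane-1,1-diyl)bis[7-hydroxy-2,2-dimethyl-5-(triisopropylsilyloxy)chroman-6,8-diyl]}bis(2-methylpropan-1-one)
Product: 20 1,1'-[(6-methylheptane-1,1-diyl)bis(5,7-dihydroxy-2,2-dimethylchroman-6,8-diyl)]bis(2-methylpropan-1-one)
Conditions: Bu4NF, AcOH, THF, 0 °C
Reagents that add atoms: none
Why: Fluoride cleavage of aryl silyl ethers (Si–F bond formation with a phenoxide leaving group); acetic acid buffers the medium so that the polyphenol is released as the neutral compound and not as an oxidisable, scrambling-prone phenolate.

## Compound list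

1 | 6-methylheptanal | CC(C)CCCCC=O | starting material
2 | ethynyltrimethylsilane | C#C[Si](C)(C)C | starting material
3 | lithium (trimethylsilyl)acetylide | [Li]C#C[Si](C)(C)C | intermediate
4 | 8-methyl-1-(trimethylsilyl)non-1-yn-3-ol (racemic) | CC(C)CCCCC(O)C#C[Si](C)(C)C | intermediate
5 | 8-methyl-1-(trimethylsilyl)non-1-yn-3-yl methanesulfonate (racemic) | CC(C)CCCCC(OS(C)(=O)=O)C#C[Si](C)(C)C | intermediate
6 | dimethyl[(trimethylsilyl)ethynyl]aluminium | C[Al](C)C#C[Si](C)(C)C | intermediate
7 | 3-(5-methylhexyl)-1,5-bis(trimethylsilyl)penta-1,4-diyne | CC(C)CCCCC(C#C[Si](C)(C)C)C#C[Si](C)(C)C | intermediate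
8 | 3-(5-methylhexyl)penta-1,4-diyne | CC(C)CCCCC(C#C)C#C | intermediate
9 | [3-(5-methylhexyl)penta-1,4-diyne-1,5-diyl]dilithium (dilithium diacetylide) | CC(C)CCCCC(C#C[Li])C#C[Li] | intermediate
10 | dilithium 3-(5-methylhexyl)penta-1,4-diyne-1,5-bis(olate) (dilithium bis(ynolate)) | CC(C)CCCCC(C#CO[Li])C#CO[Li] | intermediate
11 | 3-(5-methylhexyl)-1,5-bis(triisopropylsilyloxy)penta-1,4-diyne | CC(C)CCCCC(C#CO[Si](C(C)C)(C(C)C)C(C)C)C#CO[Si](C(C)C)(C(C)C)C(C)C | intermediate
12 | cyclobutane-1,3-dione | O=C1CC(=O)C1 | starting material
13 | 3-methylbut-2-en-1-yl acetate | CC(=O)OCC=C(C)C | starting material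
14 | 3-hydroxy-2-(3-methylbut-2-en-1-yl)cyclobut-2-en-1-one | CC(C)=CCC1=C(O)CC1=O | intermediate
15 | 3,3-dimethyl-2-oxabicyclo[4.2.0]oct-1(6)-en-7-one | O=C1CC2=C1CCC(C)(C)O2 | intermediate
16 | (6,6-dimethyl-2-methylideneoxan-3-ylidene)methanone (pyran-fused vinylketene) | O=C=C1CCC(C)(C)OC1=C | intermediate
17 | 2,2-dimethyl-6-[8-methyl-1-(triisopropylsilyloxy)non-1-yn-3-yl]-5-(triisopropylsilyloxy)chroman-7-ol (racemic) | CC(C)CCCCC(C#CO[Si](C(C)C)(C(C)C)C(C)C)c1c(O[Si](C(C)C)(C(C)C)C(C)C)c2CCC(C)(C)Oc2cc1O | intermediate
18 | 6,6'-(6-methylheptane-1,1-diyl)bis[2,2-dimethyl-5-(triisopropylsilyloxy)chroman-7-ol] | CC(C)CCCCC(c1c(O[Si](C(C)C)(C(C)C)C(C)C)c2CCC(C)(C)Oc2cc1O)c1c(O[Si](C(C)C)(C(C)C)C(C)C)c2CCC(C)(C)Oc2cc1O | intermediate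
19 | 1,1'-{(6-methylheptane-1,1-diyl)bis[7-hydroxy-2,2-dimethyl-5-(triisopropylsilyloxy)chroman-6,8-diyl]}bis(2-methylpropan-1-one) | CC(C)CCCCC(c1c(O[Si](C(C)C)(C(C)C)C(C)C)c2CCC(C)(C)Oc2c(C(=O)C(C)C)c1O)c1c(O[Si](C(C)C)(C(C)C)C(C)C)c2CCC(C)(C)Oc2c(C(=O)C(C)C)c1O | intermediate
20 | 1,1'-[(6-methylheptane-1,1-diyl)bis(5,7-dihydroxy-2,2-dimethylchroman-6,8-diyl)]bis(2-methylpropan-1-one) | CC(C)CCCCC(c1c(O)c2c(c(C(=O)C(C)C)c1O)OC(C)(C)CC2)c1c(O)c2c(c(C(=O)C(C)C)c1O)OC(C)(C)CC2 | target

## Step count and least certain steps

Total: 10 steps. Longest linear sequence: 8 steps (steps 1–5, 8, 9, 10); the cyclobutenone branch (steps 6 and 7) joins at step 8.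

Step 8 (key step, proposed new method).
- What may go wrong: the vinylogous-ester stabilisation of 15 may hold back electrocyclic opening until temperatures at which the siloxyalkynes degrade. After the first annulation, the new C7 hydroxyl of 17 may add across the remaining siloxyalkyne faster than the second cycloaddition occurs. The phenols formed may be acylated by vinylketene 16.
- Fallback (known chemistry): the double annulation is given up and the bridge is made last. The route is left at aldehyde 1. It is condensed in aqueous-methanolic KOH at room temperature with two equivalents of 1-(5,7-dihydroxy-2,2-dimethylchroman-8-yl)-2-methylpropan-1-one F1. This ketone comes from commercial 2-methyl-1-(2,4,6-trihydroxyphenyl)propan-1-one by acid-mediated prenylation–cyclisation with 2-methylbut-3-en-2-ol and separation from its 6-acyl isomer. Phenolate hydroxyalkylation at C6, loss of water to the ortho-quinone methide and conjugate addition of the second phenolate should give target 20 directly.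

Step 5.
- What may go wrong: base-mediated propargyl–allenyl isomerisation at the stage of partly metalated or partly oxygenated species, where the central C–H is no longer protected by two anionic termini. Incomplete twofold oxygenation, and consumption of the silyl triflate by tert-butoxide, are further risks.
- Fallback: the acidic hydrogen is taken out of the problem by carrying the bridge carbon as a tertiary methyl ether until both arenes exist. Setting out from alcohol 4:
  - Dess–Martin oxidation gives 8-methyl-1-(trimethylsilyl)non-1-yn-3-one F2.
  - Addition of acetylide 3 (generated again from 2 and n-BuLi) and methylation of the alkoxide in the same flask (MeI, DMPU) gives 3-methoxy-3-(5-methylhexyl)-1,5-bis(trimethylsilyl)penta-1,4-diyne F3.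
  - K2CO3 in methanol gives 3-methoxy-3-(5-methylhexyl)penta-1,4-diyne F4.
  - The oxygenation–silylation of step 5, now on a substrate without any propargylic hydrogen, gives 3-methoxy-3-(5-methylhexyl)-1,5-bis(triisopropylsilyloxy)penta-1,4-diyne F5.
  - Heating with 15 as in step 8 gives 6,6'-(1-methoxy-6-methylheptane-1,1-diyl)bis[2,2-dimethyl-5-(triisopropylsilyloxy)chroman-7-ol] F6.
  - Ionic hydrogenation of the doubly benzylic ether (Et3SiH, CF3CO2H, CH2Cl2, low temperature) brings the route back at 18.

Step 6.
- What may go wrong: competing O-allylation that does not revert, double allylation at C2, and ring cleavage of the sensitive four-membered dione during the reaction or work-up.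
- Fallback: the pyran ring is built by annulation instead of allylation. Setting out from dione 12, condensation with 3-methylbut-2-enal under ethylenediammonium diacetate catalysis (Knoevenagel condensation, then oxa-6π electrocyclisation) gives 3,3-dimethyl-2-oxabicyclo[4.2.0]octa-1(6),4-dien-7-one F7. Hydrogenation of its disubstituted pyran alkene over Pd/C, which should leave the tetrasubstituted vinylogous-ester double bond untouched, returns the route at 15 and bypasses 14.

Step 9.
- What may go wrong: acid-induced retro-Friedel–Crafts fragmentation of the electron-rich diarylmethine (ipso protonation or ipso acylation at C6 with loss of an ortho-quinone-methide-type cation), and premature loss of the silyl ethers followed by O-acylation.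
- Fallback: the acyl group is delivered by an anionic route. Setting out from 18:
  - Bromination at the only free arene carbon with N-bromosuccinimide at low temperature gives 6,6'-(6-methylheptane-1,1-diyl)bis[8-bromo-2,2-dimethyl-5-(triisopropylsilyloxy)chroman-7-ol] F8.
  - Esterification of the C7 hydroxyls (i-PrCOCl, Et3N, DMAP) gives (6-methylheptane-1,1-diyl)bis[8-bromo-2,2-dimethyl-5-(triisopropylsilyloxy)chroman-6,7-diyl] bis(2-methylpropanoate) F9.
  - Bromine–lithium exchange with t-BuLi at −78 °C triggers an anionic Fries rearrangement (1,3 O→C acyl shift) that returns the route at 19.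

Step 3.
- What may go wrong: delivery of the alkynyl group to the distal alkyne carbon (allenyne formation), transfer of a methyl group from aluminium in place of the alkynyl group, or elimination of the mesylate to an enyne.
- Fallback: the substitution is run as a Nicholas reaction. Setting out from alcohol 4, complexation with Co2(CO)8 gives hexacarbonyl[μ-8-methyl-1-(trimethylsilyl)non-1-yn-3-ol]dicobalt F10. BF3·OEt2 generates the cobalt-stabilised propargylic cation, which can be attacked only at the propargylic carbon; alane 6 converts it to hexacarbonyl{μ-[3-(5-methylhexyl)-1,5-bis(trimethylsilyl)penta-1,4-diyne]}dicobalt F11. Oxidative decomplexation with (NH4)2Ce(NO3)6 returns the route at 7.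

## Further compounds

F1 | step 8 | 1-(5,7-dihydroxy-2,2-dimethylchroman-8-yl)-2-methylpropan-1-one | CC(C)C(=O)c1c(O)cc(O)c2CCC(C)(C)Oc12
F2 | step 5 | 8-methyl-1-(trimethylsilyl)non-1-yn-3-one | CC(C)CCCCC(=O)C#C[Si](C)(C)C
F3 | step 5 | 3-methoxy-3-(5-methylhexyl)-1,5-bis(trimethylsilyl)penta-1,4-diyne | CC(C)CCCCC(OC)(C#C[Si](C)(C)C)C#C[Si](C)(C)C
F4 | step 5 | 3-methoxy-3-(5-methylhexyl)penta-1,4-diyne | CC(C)CCCCC(OC)(C#C)C#C
F5 | step 5 | 3-methoxy-3-(5-methylhexyl)-1,5-bis(triisopropylsilyloxy)penta-1,4-diyne | CC(C)CCCCC(OC)(C#CO[Si](C(C)C)(C(C)C)C(C)C)C#CO[Si](C(C)C)(C(C)C)C(C)C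
F6 | step 5 | 6,6'-(1-methoxy-6-methylheptane-1,1-diyl)bis[2,2-dimethyl-5-(triisopropylsilyloxy)chroman-7-ol] | CC(C)CCCCC(OC)(c1c(O[Si](C(C)C)(C(C)C)C(C)C)c2CCC(C)(C)Oc2cc1O)c1c(O[Si](C(C)C)(C(C)C)C(C)C)c2CCC(C)(C)Oc2cc1O
F7 | step 6 | 3,3-dimethyl-2-oxabicyclo[4.2.0]octa-1(6),4-dien-7-one | O=C1CC2=C1C=CC(C)(C)O2
F8 | step 9 | 6,6'-(6-methylheptane-1,1-diyl)bis[8-bromo-2,2-dimethyl-5-(triisopropylsilyloxy)chroman-7-ol] | CC(C)CCCCC(c1c(O[Si](C(C)C)(C(C)C)C(C)C)c2CCC(C)(C)Oc2c(Br)c1O)c1c(O[Si](C(C)C)(C(C)C)C(C)C)c2CCC(C)(C)Oc2c(Br)c1O
F9 | step 9 | (6-methylheptane-1,1-diyl)bis[8-bromo-2,2-dimethyl-5-(triisopropylsilyloxy)chroman-6,7-diyl] bis(2-methylpropanoate) | CC(C)CCCCC(c1c(O[Si](C(C)C)(C(C)C)C(C)C)c2CCC(C)(C)Oc2c(Br)c1OC(=O)C(C)C)c1c(O[Si](C(C)C)(C(C)C)C(C)C)c2CCC(C)(C)Oc2c(Br)c1OC(=O)C(C)C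
F10 | step 3 | hexacarbonyl[μ-8-methyl-1-(trimethylsilyl)non-1-yn-3-ol]dicobalt (Co–Co), racemic | CC(C)CCCCC(O)C12C3([Si](C)(C)C)[Co]1(=C=O)(=C=O)(=C=O)[Co]23(=C=O)(=C=O)=C=O
F11 | step 3 | hexacarbonyl{μ-[3-(5-methylhexyl)-1,5-bis(trimethylsilyl)penta-1,4-diyne]}dicobalt (Co–Co), one alkyne complexed, racemic | CC(C)CCCCC(C#C[Si](C)(C)C)C12C3([Si](C)(C)C)[Co]1(=C=O)(=C=O)(=C=O)[Co]23(=C=O)(=C=O)=C=O
A1 | alternative 1 | 3,3'-(6-methylheptane-1,1-diyl)bis[4-(benzyloxy)-6-(3-methyl-2-oxobutyl)-2H-pyran-2-one] | CC(C)CCCCC(c1c(OCc2ccccc2)cc(CC(=O)C(C)C)oc1=O)c1c(OCc2ccccc2)cc(CC(=O)C(C)C)oc1=O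
A2 | alternative 1 | 1,1'-{(6-methylheptane-1,1-diyl)bis[4-(benzyloxy)-2,6-dihydroxy-3,1-phenylene]}bis(2-methylpropan-1-one) | CC(C)CCCCC(c1c(OCc2ccccc2)cc(O)c(C(=O)C(C)C)c1O)c1c(OCc2ccccc2)cc(O)c(C(=O)C(C)C)c1O
A3 | alternative 2 | 1,1'-{(6-methylheptane-1,1-diyl)bis[4-(benzyloxy)-2,6-dihydroxy-5-(3-methylbut-2-en-1-yl)-3,1-phenylene]}bis(2-methylpropan-1-one) | CC(C)CCCCC(c1c(OCc2ccccc2)c(CC=C(C)C)c(O)c(C(=O)C(C)C)c1O)c1c(OCc2ccccc2)c(CC=C(C)C)c(O)c(C(=O)C(C)C)c1O
A4 | alternative 2 | 1,1'-[(6-methylheptane-1,1-diyl)bis(5-benzyloxy-7-hydroxy-2,2-dimethylchroman-6,8-diyl)]bis(2-methylpropan-1-one) | CC(C)CCCCC(c1c(OCc2ccccc2)c2CCC(C)(C)Oc2c(C(=O)C(C)C)c1O)c1c(OCc2ccccc2)c2CCC(C)(C)Oc2c(C(=O)C(C)C)c1O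
A5 | alternative 3 | 3-methylbut-2-enal | CC(C)=CC=O
A6 | alternative 3 | 1,1'-[(6-methylheptane-1,1-diyl)bis(5-benzyloxy-7-hydroxy-2,2-dimethyl-2H-chromene-6,8-diyl)]bis(2-methylpropan-1-one) | CC(C)CCCCC(c1c(OCc2ccccc2)c2C=CC(C)(C)Oc2c(C(=O)C(C)C)c1O)c1c(OCc2ccccc2)c2C=CC(C)(C)Oc2c(C(=O)C(C)C)c1O
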